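**Retrosynthetic overview**

1. Feature: in the indane of the target (C1 = diaryl methine, C2 = isopropylidene carbon, C3 = CH2, C3a/C7a = fusion carbons, C7 = formyl carbon), C1 is bonded to three carbon groups: C7a of ring A, the benzodioxane aryl carbon and C2. It can therefore enter as a palladium carbene carbon that takes up C7a first and C2 of an ortho-prenyl group second.
2. Key disconnection: C7a–C1 and C1–C2 together (cyclopentane ring C1–C2–C3–C3a–C7a). This gives a ring-A aryl triflate carrying ortho-prenyl, MOM ether and dioxolane-masked formyl, and the N-tosylhydrazone of the benzodioxane aldehyde, whose formyl carbon becomes C1.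
3. Ring-A triflate: 2,6-dihydroxybenzaldehyde, mono-MOM ether, O-allyl ether, Claisen shift to the free ortho carbon, cross-metathesis to prenyl, triflation, dioxolane.
4. Benzodioxane: creosol, ortho-formylation, demethylation; dioxane ring from the catecholate dianion and (R)-3,3-dimethylglycidyl tosylate (Sharpless epoxidation of prenol), by O–CH2 bond formation and then 6-exo epoxide opening with inversion to the (S) centre.
5. Order of ring formation: dioxane ring (step 10), then the cyclopentane ring with C1 (step 12); mild acid unmasks the salicylaldehyde last (step 13).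

Key step: step 12

Assumption: D-(−)-diisopropyl tartrate is taken to give the (2R)-epoxy alcohol from prenol (mirror image of the (2S) product of the L-(+)-tartrate catalyst); which BINAP antipode is matched to the (S)-dioxane centre in step 12 cannot be predicted and is fixed by running both.

**Route**

Step 1
Reactants: 1 2,6-dihydroxybenzaldehyde
Product: 2 2-hydroxy-6-(methoxymethoxy)benzaldehyde
Conditions: MOMCl (1.05 equiv), i-Pr2NEt, CH2Cl2, 0 → 20 °C
Reagents that add atoms: chloromethyl methyl ether, COCCl
Why: Williamson-type O-alkylation of a phenol, in which the second hydroxyl of this symmetrical diol stays hydrogen-bonded to the formyl group and is far less nucleophilic, so one equivalent of reagent should stop at the mono-ether.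

Step 2
Reactants: 2 2-hydroxy-6-(methoxymethoxy)benzaldehyde
Product: 3 2-(methoxymethoxy)-6-(prop-2-en-1-yloxy)benzaldehyde
Conditions: allyl bromide, K2CO3, DMF, 50 °C
Reagents that add atoms: allyl bromide, C=CCBr
Why: Williamson ether synthesis on the remaining hydrogen-bonded phenol, for which carbonate in warm DMF is sufficient and which leaves the MOM ether and the aldehyde untouched.

Step 3
Reactants: 3 2-(methoxymethoxy)-6-(prop-2-en-1-yloxy)benzaldehyde
Product: 5 2-hydroxy-6-(methoxymethoxy)-3-(prop-2-en-1-yl)benzaldehyde, via ortho-dienone 4 (not isolated)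
Conditions: N,N-diethylaniline, 190 °C
Reagents that add atoms: none
Why: aromatic Claisen rearrangement, in which the [3,3]-sigmatropic shift can deliver the allyl group only to the one free ortho carbon and tautomerisation of dienone 4 restores the phenol beside the formyl group, so the positions of the future triflate and side chain are fixed without a regiochemical choice.

Step 4
Reactants: 5 2-hydroxy-6-(methoxymethoxy)-3-(prop-2-en-1-yl)benzaldehyde
Product: 6 2-hydroxy-6-(methoxymethoxy)-3-(3-methylbut-2-en-1-yl)benzaldehyde
Conditions: (H2IMes)(PCy3)Cl2Ru=CHPh (second-generation Grubbs catalyst, 3 mol%), 2-methylbut-2-ene/CH2Cl2, 40 °C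
Reagents that add atoms: 2-methylbut-2-ene, CC=C(C)C
Why: olefin cross-metathesis of a terminal allyl arene with excess 2-methylbut-2-ene is the standard allyl-to-prenyl conversion, the trisubstituted product is no longer a metathesis substrate, and free phenol and aldehyde are tolerated by the ruthenium carbene.

Step 5
Reactants: 6 2-hydroxy-6-(methoxymethoxy)-3-(3-methylbut-2-en-1-yl)benzaldehyde
Product: 7 2-formyl-3-(methoxymethoxy)-6-(3-methylbut-2-en-1-yl)phenyl trifluoromethanesulfonate
Conditions: Tf2O, pyridine, CH2Cl2, 0 °C
Reagents that add atoms: trifluoromethanesulfonic anhydride, O=S(=O)(OS(=O)(=O)C(F)(F)F)C(F)(F)F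
Why: O-sulfonylation of the phenol, with pyridine buffering the triflic acid so that the MOM ether and the prenyl double bond should survive.

Step 6
Reactants: 7 2-formyl-3-(methoxymethoxy)-6-(3-methylbut-2-en-1-yl)phenyl trifluoromethanesulfonate
Product: 8 2-(1,3-dioxolan-2-yl)-3-(methoxymethoxy)-6-(3-methylbut-2-en-1-yl)phenyl trifluoromethanesulfonate
Conditions: TMSOCH2CH2OTMS, TMSOTf (5 mol%), CH2Cl2, −78 → −20 °C; pyridine quench
Reagents that add atoms: 1,2-bis(trimethylsilyloxy)ethane, C[Si](C)(C)OCCO[Si](C)(C)C
Why: Noyori acetalisation, whose aprotic low-temperature conditions (driven by Si–O–Si bond formation) should convert even a di-ortho-substituted aldehyde into its dioxolane while sparing the aryl MOM ether that protic acid would exchange; the mask is needed because a free aldehyde would react with the diazo compound and the hydrazone in step 12.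

Step 7
Reactants: 9 2-methoxy-4-methylphenol (creosol)
Product: 11 2-hydroxy-3-methoxy-5-methylbenzaldehyde, via benzylic alcohol 10 (not isolated)
Conditions: MgCl2, Et3N, (CH2O)n, MeCN, 80 °C
Reagents that add atoms: paraformaldehyde (formaldehyde), C=O
Why: magnesium-mediated ortho-formylation of a phenol (Casnati–Skattebøl reaction), in which the magnesium phenoxide is hydroxymethylated at its only free ortho position and benzylic alcohol 10 is oxidised in the flask by hydride transfer to a second formaldehyde.

Step 8
Reactants: 11 2-hydroxy-3-methoxy-5-methylbenzaldehyde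
Product: 13 2,3-dihydroxy-5-methylbenzaldehyde, via bromoborole 12 (not isolated)
Conditions: BBr3, CH2Cl2, −78 → 0 °C; then H2O
Reagents that add atoms: none
Why: Lewis-acid cleavage of an aryl methyl ether (BBr3 demethylation), in which bromide attacks the methyl group of the boron-complexed ether, the cyclic aryl borate 12 is hydrolysed on work-up, and the non-enolisable aryl aldehyde tolerates the reagent at low temperature.

Step 9
Reactants: 14 3-methylbut-2-en-1-ol (prenol)
Product: 16 [(2R)-3,3-dimethyloxiran-2-yl]methyl 4-methylbenzenesulfonate, via epoxy alcohol 15 (not isolated)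
Conditions: Ti(OiPr)4 (5 mol%), D-(−)-diisopropyl tartrate (6 mol%), t-BuOOH, 4 Å molecular sieves, CH2Cl2, −20 °C; then P(OMe)3; then Et3N, DMAP (cat.), TsCl, −20 → 0 °C
Reagents that add atoms: tert-butyl hydroperoxide, CC(C)(C)OO; 4-methylbenzenesulfonyl chloride, Cc1ccc(cc1)S(Cl)(=O)=O
Why: Sharpless asymmetric epoxidation with in-situ sulfonylation, in which the titanium D-(−)-tartrate catalyst delivers oxygen to the alkene face that gives the (2R)-epoxide and the small, water-soluble epoxy alcohol 15 is tosylated without isolation once excess hydroperoxide has been reduced by the phosphite.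

Step 10
Reactants: 13 2,3-dihydroxy-5-methylbenzaldehyde; 16 [(2R)-3,3-dimethyloxiran-2-yl]methyl 4-methylbenzenesulfonate
Product: 18 (3S)-3-(2-hydroxypropan-2-yl)-7-methyl-2,3-dihydro-1,4-benzodioxine-5-carbaldehyde, via epoxy ether 17 (not isolated)
Conditions: NaH (2.05 equiv), DMSO, 20 °C; add 16, 20 °C, then 70 °C; H2O quench
Reagents that add atoms: none
Why: regioselective O-alkylation of a catecholate dianion followed by intramolecular Williamson-type epoxide opening, in which the non-chelated oxygen meta to the formyl group is the more nucleophilic and displaces the primary tosylate by SN2, and the remaining ortho-formyl phenoxide of 17 then opens the epoxide at its secondary carbon in a 6-exo-tet closure (7-endo attack at the tertiary carbon being disfavoured) with inversion, turning the (R)-epoxide carbon into the (S)-dioxane centre and leaving the tertiary alcohol.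

Step 11
Reactants: 18 (3S)-3-(2-hydroxypropan-2-yl)-7-methyl-2,3-dihydro-1,4-benzodioxine-5-carbaldehyde
Product: 19 N'-[(E)-{(3S)-3-(2-hydroxypropan-2-yl)-7-methyl-2,3-dihydro-1,4-benzodioxin-5-yl}methylidene]-4-methylbenzenesulfonohydrazide
Conditions: TsNHNH2, MeOH, 50 °C
Reagents that add atoms: 4-methylbenzenesulfonohydrazide, Cc1ccc(cc1)S(=O)(=O)NN
Why: condensation of an aldehyde with a sulfonyl hydrazide to the (E)-N-tosylhydrazone, which does not involve the tertiary alcohol or the dioxane centre.

Step 12
Reactants: 8 2-(1,3-dioxolan-2-yl)-3-(methoxymethoxy)-6-(3-methylbut-2-en-1-yl)phenyl trifluoromethanesulfonate; 19 N'-[(E)-{(3S)-3-(2-hydroxypropan-2-yl)-7-methyl-2,3-dihydro-1,4-benzodioxin-5-yl}methylidene]-4-methylbenzenesulfonohydrazide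
Product: 21 2-{(2S)-8-[(1S)-7-(1,3-dioxolan-2-yl)-6-(methoxymethoxy)-2-(propan-2-ylidene)-2,3-dihydro-1H-inden-1-yl]-6-methyl-2,3-dihydro-1,4-benzodioxin-2-yl}propan-2-ol, via diazo compound 20 (not isolated)
Conditions: Pd2(dba)3 (5 mol%), BINAP (12 mol%, antipode matched to the substrate), Cs2CO3 (2.5 equiv), 4 Å molecular sieves, 1,4-dioxane, 90 °C, 19 added in portions
Reagents that add atoms: none
Why: Proposed new method: zerovalent palladium inserts into the C–OTf bond of 8 to give a cationic arylpalladium (triflate does not coordinate, so the chelating bisphosphine stays on the metal), this captures diazo compound 20 released from 19 by Cs2CO3 (Bamford–Stevens fragmentation), and 1,1-migratory insertion of the aryl group into the palladium carbene forms C7a–C1 as a diarylmethylpalladium that has no β-hydrogen. That intermediate closes the cyclopentane ring by 5-exo-trig syn-carbopalladation of the prenyl double bond (C1–C2), and β-hydride loss from the resulting tertiary alkylpalladium gives the C2=CMe2 alkene and, with base, zerovalent palladium again. The closest known reaction type is the palladium-catalysed coupling of aryl halides or triflates with N-tosylhydrazones in which the benzylic palladium from carbene insertion is trapped by a tethered alkene; new here are the trisubstituted alkene acceptor and ligand control of a diarylmethine centre. C1 is set in the aryl-to-carbene migration, where the chiral bisphosphine selects the carbene face, and is carried with retention through the alkene insertion; because the dioxane centre is already (S), the (1S) and (1R) products are diastereomers and the minor one can be removed by chromatography. The order of events is secured by the substrate, since the arylpalladium itself could reach the alkene only through a 4-exo or 5-endo transition state, and hydride loss toward C2–H should prevail because a palladium hydride still bound to an isopropenyl isomer can re-add to that 1,1-disubstituted alkene whereas the tetrasubstituted alkene dissociates.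

Step 13
Reactants: 21 2-{(2S)-8-[(1S)-7-(1,3-dioxolan-2-yl)-6-(methoxymethoxy)-2-(propan-2-ylidene)-2,3-dihydro-1H-inden-1-yl]-6-methyl-2,3-dihydro-1,4-benzodioxin-2-yl}propan-2-ol
Product: 23 (3S)-5-hydroxy-3-[(3S)-3-(2-hydroxypropan-2-yl)-7-methyl-2,3-dihydro-1,4-benzodioxin-5-yl]-2-(propan-2-ylidene)-2,3-dihydro-1H-indene-4-carbaldehyde (diaporindene H), via MOM-protected aldehyde 22 (not isolated)
Conditions: 2 M aq. HCl, THF, 40 °C
Reagents that add atoms: water, O
Why: acid-catalysed acetal hydrolysis, in which the dioxolane should go first and the aryl MOM ether, then ortho to the free formyl group, should follow under the same conditions, while dilute aqueous acid at this temperature should neither protonate the tetrasubstituted double bond nor ionise the tertiary alcohol flanked by ether carbons, so C1 and the dioxane centre are untouched.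

**Compound list**

1 | 2,6-dihydroxybenzaldehyde | O=Cc1c(O)cccc1O | starting material
2 | 2-hydroxy-6-(methoxymethoxy)benzaldehyde | O=Cc1c(O)cccc1OCOC | intermediate
3 | 2-(methoxymethoxy)-6-(prop-2-en-1-yloxy)benzaldehyde | O=Cc1c(OCC=C)cccc1OCOC | intermediate
4 | 2-formyl-3-(methoxymethoxy)-6-(prop-2-en-1-yl)cyclohexa-2,4-dien-1-one (Claisen ortho-dienone, racemic, not isolated) | C=CCC1C=CC(OCOC)=C(C=O)C1=O | intermediate
5 | 2-hydroxy-6-(methoxymethoxy)-3-(prop-2-en-1-yl)benzaldehyde | O=Cc1c(O)c(CC=C)ccc1OCOC | intermediate
6 | 2-hydroxy-6-(methoxymethoxy)-3-(3-methylbut-2-en-1-yl)benzaldehyde | O=Cc1c(O)c(CC=C(C)C)ccc1OCOC | intermediate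
7 | 2-formyl-3-(methoxymethoxy)-6-(3-methylbut-2-en-1-yl)phenyl trifluoromethanesulfonate | O=Cc1c(OS(=O)(=O)C(F)(F)F)c(CC=C(C)C)ccc1OCOC | intermediate
8 | 2-(1,3-dioxolan-2-yl)-3-(methoxymethoxy)-6-(3-methylbut-2-en-1-yl)phenyl trifluoromethanesulfonate | CC(C)=CCc1ccc(OCOC)c(C2OCCO2)c1OS(=O)(=O)C(F)(F)F | intermediate
9 | 2-methoxy-4-methylphenol (creosol) | COc1cc(C)ccc1O | starting material
10 | 2-(hydroxymethyl)-6-methoxy-4-methylphenol (not isolated) | COc1cc(C)cc(CO)c1O | intermediate
11 | 2-hydroxy-3-methoxy-5-methylbenzaldehyde | COc1cc(C)cc(C=O)c1O | intermediate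
12 | 2-bromo-6-methyl-1,3,2-benzodioxaborole-4-carbaldehyde (not isolated) | O=Cc1cc(C)cc2OB(Br)Oc12 | intermediate
13 | 2,3-dihydroxy-5-methylbenzaldehyde | O=Cc1cc(C)cc(O)c1O | intermediate
14 | 3-methylbut-2-en-1-ol (prenol) | CC(C)=CCO | starting material
15 | [(2R)-3,3-dimethyloxiran-2-yl]methanol (not isolated) | OC[C@H]1OC1(C)C | intermediate
16 | [(2R)-3,3-dimethyloxiran-2-yl]methyl 4-methylbenzenesulfonate | Cc1ccc(cc1)S(=O)(=O)OC[C@H]1OC1(C)C | intermediate
17 | 3-{[(2R)-3,3-dimethyloxiran-2-yl]methoxy}-2-hydroxy-5-methylbenzaldehyde (not isolated) | O=Cc1cc(C)cc(OC[C@H]2OC2(C)C)c1O | intermediate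
18 | (3S)-3-(2-hydroxypropan-2-yl)-7-methyl-2,3-dihydro-1,4-benzodioxine-5-carbaldehyde | O=Cc1cc(C)cc2c1O[C@H](C(C)(C)O)CO2 | intermediate
19 | N'-[(E)-{(3S)-3-(2-hydroxypropan-2-yl)-7-methyl-2,3-dihydro-1,4-benzodioxin-5-yl}methylidene]-4-methylbenzenesulfonohydrazide | Cc1ccc(cc1)S(=O)(=O)N/N=C/c1cc(C)cc2c1O[C@H](C(C)(C)O)CO2 | intermediate
20 | 2-[(2S)-8-(diazomethyl)-6-methyl-2,3-dihydro-1,4-benzodioxin-2-yl]propan-2-ol (not isolated) | [N-]=[N+]=Cc1cc(C)cc2c1O[C@H](C(C)(C)O)CO2 | intermediate
21 | 2-{(2S)-8-[(1S)-7-(1,3-dioxolan-2-yl)-6-(methoxymethoxy)-2-(propan-2-ylidene)-2,3-dihydro-1H-inden-1-yl]-6-methyl-2,3-dihydro-1,4-benzodioxin-2-yl}propan-2-ol | CC(C)=C1Cc2ccc(OCOC)c(C3OCCO3)c2[C@H]1c1cc(C)cc2c1O[C@H](C(C)(C)O)CO2 | intermediate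
22 | (3S)-3-[(3S)-3-(2-hydroxypropan-2-yl)-7-methyl-2,3-dihydro-1,4-benzodioxin-5-yl]-5-(methoxymethoxy)-2-(propan-2-ylidene)-2,3-dihydro-1H-indene-4-carbaldehyde (not isolated) | CC(C)=C1Cc2ccc(OCOC)c(C=O)c2[C@H]1c1cc(C)cc2c1O[C@H](C(C)(C)O)CO2 | intermediate
23 | (3S)-5-hydroxy-3-[(3S)-3-(2-hydroxypropan-2-yl)-7-methyl-2,3-dihydro-1,4-benzodioxin-5-yl]-2-(propan-2-ylidene)-2,3-dihydro-1H-indene-4-carbaldehyde (diaporindene H) | CC(C)=C1Cc2ccc(O)c(C=O)c2[C@H]1c1cc(C)cc2c1O[C@H](C(C)(C)O)CO2 | target

**Step count and risks**

Total steps: 13. Longest linear sequence: 8 (steps 1–6, 12, 13).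

Steps most likely to fail:

1. Step 12 (proposed new method). What may go wrong:
 - insertion of the trisubstituted alkene into the crowded diarylmethyl–palladium bond is slow, so the benzylic palladium is drained by protonation, sulfinate capture or carbene dimerisation;
 - facial control in the aryl migration is weak or mismatched with the dioxane centre;
 - hydride is lost from a methyl group instead of C2–H.

 Fallback (known chemistry; sets out from 8 and 18, returns at 21): the two bonds are made in separate polar steps. Miyaura borylation of 8 (Pd(dppf)Cl2, B2pin2, KOAc, 1,4-dioxane, 80 °C) would give the aryl pinacol boronate F1. Rhodium-catalysed 1,2-addition of F1 to aldehyde 18 ([Rh(cod)OH]2, dioxane/H2O, 70 °C) would give the diarylmethanol F2 as a mixture of carbinol epimers, which does not matter because that carbon is ionised next. Ms2O and 2,6-lutidine in CH2Cl2 (−40 → 0 °C) would generate the ortho-alkoxy-stabilised diarylmethyl cation, which the prenyl alkene captures in a 5-exo cation–olefin cyclisation. Proton loss from the tertiary cation should give 21 together with its C1 epimer F3 (a diastereomer, separable by chromatography because the dioxane centre is fixed) and the isopropenyl isomer F4. F4 is converged on 21 by cobalt-hydride hydrogen-atom-transfer isomerisation (Co(tBu4-salen)Cl, PhSiH3, benzene, 20 °C), which moves the double bond by one position only. The same isomerisation would rescue material from step 12 in which hydride loss went toward a methyl group.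

2. Step 13. What may go wrong: the acid moves the exocyclic double bond into conjugation with the two aryl rings, which erases C1, before cleavage of the MOM ether is complete. Fallback (sets out from 21, returns at 23; no compound outside the list, F0): two isolated stages with different cleavage mechanisms. Acetal exchange with PPTS in wet acetone at 40 °C would give 22, now isolated. ZnBr2 and n-PrSH in CH2Cl2 at 0 °C would then remove the MOM group within minutes by thiol capture of the zinc-activated, formyl-chelated acetal, without Brønsted acid or heat.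

3. Step 10. What may go wrong: ring closure stalls at the epoxy ether because the chelated ortho-formyl phenoxide is a poor nucleophile toward the hindered secondary epoxide carbon, and forcing it leads to 7-endo opening or intermolecular etherification. Fallback (sets out from 13 and 16, returns at 18): the reaction is stopped after the alkylation at 20 °C and 17 is isolated. Its epoxide is hydrolysed with dilute HClO4 in THF/H2O at 0 °C; water enters at the tertiary carbon, so the secondary C–O bond and its configuration are kept, giving the diol F5. The ring is then closed by intramolecular Mitsunobu etherification (PPh3, DIAD, THF, 0 → 20 °C) of the phenol with the secondary alcohol. This inverts that carbon exactly as the epoxide opening would have done and leaves the tertiary alcohol alone, giving 18.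

**Further compounds**

F1 | step 12 | 2-[2-(1,3-dioxolan-2-yl)-3-(methoxymethoxy)-6-(3-methylbut-2-en-1-yl)phenyl]-4,4,5,5-tetramethyl-1,3,2-dioxaborolane | CC(C)=CCc1ccc(OCOC)c(C2OCCO2)c1B1OC(C)(C)C(C)(C)O1
F2 | step 12 | 2-{(2S)-8-[[2-(1,3-dioxolan-2-yl)-3-(methoxymethoxy)-6-(3-methylbut-2-en-1-yl)phenyl](hydroxy)methyl]-6-methyl-2,3-dihydro-1,4-benzodioxin-2-yl}propan-2-ol (both carbinol epimers) | CC(C)=CCc1ccc(OCOC)c(C2OCCO2)c1C(O)c1cc(C)cc2c1O[C@H](C(C)(C)O)CO2
F3 | step 12 | 2-{(2S)-8-[(1R)-7-(1,3-dioxolan-2-yl)-6-(methoxymethoxy)-2-(propan-2-ylidene)-2,3-dihydro-1H-inden-1-yl]-6-methyl-2,3-dihydro-1,4-benzodioxin-2-yl}propan-2-ol (C1 epimer of 21) | CC(C)=C1Cc2ccc(OCOC)c(C3OCCO3)c2[C@@H]1c1cc(C)cc2c1O[C@H](C(C)(C)O)CO2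
F4 | step 12 | 2-{(2S)-8-[(1S,2R)-7-(1,3-dioxolan-2-yl)-6-(methoxymethoxy)-2-(prop-1-en-2-yl)-2,3-dihydro-1H-inden-1-yl]-6-methyl-2,3-dihydro-1,4-benzodioxin-2-yl}propan-2-ol (isopropenyl isomer, drawn 1,2-trans) | CC(=C)[C@@H]1Cc2ccc(OCOC)c(C3OCCO3)c2[C@H]1c1cc(C)cc2c1O[C@H](C(C)(C)O)CO2
F0 | step 13 | none | none
F5 | step 10 | 3-{[(2R)-2,3-dihydroxy-3-methylbutyl]oxy}-2-hydroxy-5-methylbenzaldehyde | Cc1cc(OC[C@@H](O)C(C)(C)O)c(O)c(C=O)c1
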